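**Plan**
- Retrosynthesis: cut the pyridone C3–acyl bond (aryllithium + aldehyde) and the pyridone C5–C1′ bond (aryllithium + cyclohexenone). In the decalin cut C3=C4 (ring-closing metathesis), C1–C2 (Ireland–Claisen) and, as a ring contraction, the ring-fusion bond C4a–C8a.
- Enabling feature: the carbocycle C4a–C5–C6–C7–C8–C8a carries only four CH2 groups and two cis ring-fusion CH. With C4 and C1 these are the eight carbons of cycloocta-1,3-diene, whose 4π-electrocyclisation contracts the eight-membered ring to this six-membered ring and leaves C1=C4 as a strained cyclobutene.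
- Forward, decalin: 8-ring → cis-fused 6/4 bicycle → enantioselective ring-opening cross-metathesis (opens the 4-ring, distinguishes the C1 arm from the C4 arm) → Ireland–Claisen (C1–C2) → RCM (C3=C4 closes the cyclohexene ring).
- Forward, heterocycle: 5-lithio-2,4-dialkoxypyridine + (S)-4-silyloxycyclohexenone → tertiary carbinol; Mitsunobu inversion; OH-directed epoxidation; C3-lithiation and addition to the decalin aldehyde; oxidation; fluoride deprotection; N-hydroxylation last.
- Stereochemistry: cis ring fusion from the conrotatory closure; absolute configuration at C4a/C8a from the chiral metathesis catalyst; C2 and C1 from (R)-pentenol through a chair Claisen; C1′ by anti addition to the (S)-enone, C4′ by inversion, C2′/C3′ by hydroxyl direction.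

Key step: step 1

Assumption: (2R,3E)-pent-3-en-2-ol (8) and (4S)-4-hydroxycyclohex-2-en-1-one (18) are taken as purchasable in enantiopure form, and the catalyst enantiomer in step 2 is the one that gives 6 as drawn.

**Route**

Step 1
Reactants: 1 (1Z,3Z)-cycloocta-1,3-diene
Product: 3 cis-bicyclo[4.2.0]oct-7-ene (meso), via (1Z,3E)-cycloocta-1,3-diene 2 (not isolated)
Conditions: hν (Pyrex, >300 nm), PhCOMe (sens.), C6H6, 80 °C, 0.02 M
Reagents that add atoms: none
Why: Triplet energy transfer from acetophenone isomerises one ring double bond of 1 (Z→E), and the strained diene 2 closes thermally by conrotatory 4π-electrocyclisation, which is the known photosensitised route from cycloocta-1,3-diene to bicyclo[4.2.0]oct-7-ene. The new σ-bond joins the two diene termini across the ring, so the eight-membered carbocycle contracts to the six-membered ring (four CH2 plus the two former terminal CH), while the two inner diene carbons are expelled into the fused cyclobutene, which closes by thermally allowed conrotation. Conrotation of the Z,E-diene puts both new methine hydrogens on the same face, so the ring fusion should be cis and the product meso. The step needs ring closure to win over [2+2] dimerisation of 2 and over return to 1; high dilution and working at 80 °C, where 2 should cyclise as it forms, secure this, and 3 does not absorb above 300 nm. The strain stored in the cyclobutene is what drives the ring opening in step 2.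

Step 2
Reactants: 3 cis-bicyclo[4.2.0]oct-7-ene; 4 butyl vinyl ether
Product: 6 2-[(1S,2R)-2-ethenylcyclohexyl]acetaldehyde, via (Z)-enol ether 5 (not isolated)
Conditions: enantiopure Mo monoaryloxide–pyrrolide imido alkylidene (2 mol %), C6H6, 22 °C; then 1 M HCl, THF, 0 °C
Reagents that add atoms: water, O
Why: Asymmetric ring-opening/cross-metathesis of a strained meso cyclobutene with an enol ether (a known reaction type) lets the chiral catalyst choose one of the two enantiotopic ring carbons for the alkoxyalkylidene end, which fixes the absolute configuration of both ring-fusion carbons, and mild acid hydrolysis of the enol ether then frees the aldehyde.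

Step 3
Reactants: 6 2-[(1S,2R)-2-ethenylcyclohexyl]acetaldehyde
Product: 7 2-[(1S,2R)-2-ethenylcyclohexyl]acetic acid
Conditions: NaClO2, NaH2PO4, 2-methylbut-2-ene, t-BuOH/H2O, 0 °C → rt
Reagents that add atoms: sodium chlorite, [Na+].[O-]Cl=O
Why: Pinnick oxidation converts the aldehyde to the acid while the alkene scavenger removes hypochlorite, so the vinyl group and both stereocentres should stay untouched.

Step 4
Reactants: 7 2-[(1S,2R)-2-ethenylcyclohexyl]acetic acid; 8 (2R,3E)-pent-3-en-2-ol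
Product: 9 (2R,3E)-pent-3-en-2-yl 2-[(1S,2R)-2-ethenylcyclohexyl]acetate
Conditions: DCC, DMAP (cat.), CH2Cl2, 0 °C → rt
Reagents that add atoms: none
Why: Steglich esterification acylates the secondary allylic alcohol with retention and so brings in the stereocentre that is relayed to C2 in the next step.

Step 5
Reactants: 9 (2R,3E)-pent-3-en-2-yl 2-[(1S,2R)-2-ethenylcyclohexyl]acetate
Product: 12 (2R,3S,4E)-2-[(1R,2R)-2-ethenylcyclohexyl]-3-methylhex-4-enoic acid, via silyl ketene acetal 10 (not isolated), via trimethylsilyl ester 11 (not isolated)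
Conditions: LDA, THF, −78 °C; TMSCl, −78 → 60 °C; then 1 M HCl
Reagents that add atoms: none
Why: Ireland–Claisen rearrangement: kinetic enolisation in THF should give the (E)-silyl ketene acetal, and the chair [3,3] transition state with the carbinol methyl equatorial transfers the (R) centre of the allylic ester to the new methyl-bearing carbon (decalin C2, S) and, through the enolate geometry, sets the carboxyl-bearing carbon (decalin C1, R) anti to it, with a new (E)-alkene.

Step 6
Reactants: 12 (2R,3S,4E)-2-[(1R,2R)-2-ethenylcyclohexyl]-3-methylhex-4-enoic acid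
Product: 13 (1R,2S,4aR,8aR)-2-methyl-1,2,4a,5,6,7,8,8a-octahydronaphthalene-1-carboxylic acid
Conditions: (H2IMes)(PCy3)Cl2Ru=CHPh (5 mol %), CH2Cl2, 40 °C
Reagents that add atoms: none
Why: Ring-closing metathesis of the 1,7-diene with loss of propene forms C3=C4 and the cyclohexene ring; the cis-disposed vinyl and propenyl arms should close readily to the cis-decalin and no stereocentre is touched.

Step 7
Reactants: 13 (1R,2S,4aR,8aR)-2-methyl-1,2,4a,5,6,7,8,8a-octahydronaphthalene-1-carboxylic acid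
Product: 14 [(1R,2S,4aR,8aR)-2-methyl-1,2,4a,5,6,7,8,8a-octahydronaphthalen-1-yl]methanol
Conditions: LiAlH4, THF, 0 °C → rt; then H2O
Reagents that add atoms: none
Why: Hydride reduction of the carboxylic acid to the primary alcohol leaves the isolated alkene and the α-stereocentre unchanged.

Step 8
Reactants: 14 [(1R,2S,4aR,8aR)-2-methyl-1,2,4a,5,6,7,8,8a-octahydronaphthalen-1-yl]methanol
Product: 15 (1R,2S,4aR,8aR)-2-methyl-1,2,4a,5,6,7,8,8a-octahydronaphthalene-1-carbaldehyde
Conditions: DMP, NaHCO3, CH2Cl2, 0 °C → rt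
Reagents that add atoms: none
Why: Buffered periodinane (Dess–Martin) oxidation gives the aldehyde without epimerisation, and the C1 configuration (trans to both neighbours) is also the thermodynamically preferred one.

Step 9
Reactants: 16 5-bromo-2,4-dichloropyridine
Product: 17 5-bromo-2,4-bis[2-(trimethylsilyl)ethoxy]pyridine
Conditions: NaH, Me3SiCH2CH2OH, DMF, 0 → 60 °C
Reagents that add atoms: 2-(trimethylsilyl)ethanol, C[Si](C)(C)CCO
Why: Twofold nucleophilic aromatic substitution (SNAr) replaces the 2- and 4-chlorides, both activated by the ring nitrogen, while the unactivated 5-bromide should stay.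

Step 10
Reactants: 18 (4S)-4-hydroxycyclohex-2-en-1-one
Product: 19 (4S)-4-[(trimethylsilyl)oxy]cyclohex-2-en-1-one
Conditions: TMSCl, Et3N, CH2Cl2, 0 °C
Reagents that add atoms: chlorotrimethylsilane, C[Si](C)(C)Cl
Why: O-Silylation masks the secondary alcohol as a base-labile trimethylsilyl ether for the organolithium step.

Step 11
Reactants: 17 5-bromo-2,4-bis[2-(trimethylsilyl)ethoxy]pyridine; 19 (4S)-4-[(trimethylsilyl)oxy]cyclohex-2-en-1-one
Product: 22 5-{(1R,4S)-1-[(tert-butyldimethylsilyl)oxy]-4-[(trimethylsilyl)oxy]cyclohex-2-en-1-yl}-2,4-bis[2-(trimethylsilyl)ethoxy]pyridine, via 5-lithiopyridine 20 (not isolated), via lithium alkoxide 21 (not isolated)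
Conditions: n-BuLi, THF, −78 °C; 19, −78 °C; TBSOTf, −78 → 0 °C
Reagents that add atoms: tert-butyldimethylsilyl trifluoromethanesulfonate, CC(C)(C)[Si](C)(C)OS(=O)(=O)C(F)(F)F
Why: Bromine–lithium exchange, 1,2-addition of the aryllithium to the enone anti to the pseudoaxial γ-silyloxy group (axial attack on the half-chair) and O-silylation of the tertiary alkoxide in the same flask set C1′ relative to C4′; a minor syn adduct should be separable.

Step 12
Reactants: 22 bis-silyl ether from step 11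
Product: 23 (1S,4R)-4-{4,6-bis[2-(trimethylsilyl)ethoxy]pyridin-3-yl}-4-[(tert-butyldimethylsilyl)oxy]cyclohex-2-en-1-ol
Conditions: K2CO3 (cat.), MeOH, 0 °C
Reagents that add atoms: none
Why: Mild basic methanolysis cleaves only the secondary trimethylsilyl ether, and it avoids acid, which could ionise the tertiary allylic, pyridyl-substituted centre.

Step 13
Reactants: 23 cis-configured allylic alcohol from step 12
Product: 24 (1R,4R)-4-{4,6-bis[2-(trimethylsilyl)ethoxy]pyridin-3-yl}-4-[(tert-butyldimethylsilyl)oxy]cyclohex-2-en-1-yl 4-nitrobenzoate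
Conditions: 4-O2NC6H4CO2H, PPh3, DIAD, toluene, −20 °C → rt
Reagents that add atoms: 4-nitrobenzoic acid, OC(=O)c1ccc(cc1)[N+](=O)[O-]
Why: The Mitsunobu reaction inverts the secondary allylic carbinol centre by SN2 displacement of the oxyphosphonium group, which puts the C4′ oxygen trans to the tertiary oxygen and cis to the pyridyl group.

Step 14
Reactants: 24 4-nitrobenzoate from step 13
Product: 25 (1R,4R)-4-{4,6-bis[2-(trimethylsilyl)ethoxy]pyridin-3-yl}-4-[(tert-butyldimethylsilyl)oxy]cyclohex-2-en-1-ol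
Conditions: K2CO3 (cat.), MeOH, rt
Reagents that add atoms: none
Why: Transesterification with methoxide releases the inverted allylic alcohol without touching the silyl or aryl ethers.

Step 15
Reactants: 25 trans-configured allylic alcohol from step 14
Product: 26 (1R,2R,5S,6R)-5-{4,6-bis[2-(trimethylsilyl)ethoxy]pyridin-3-yl}-5-[(tert-butyldimethylsilyl)oxy]-7-oxabicyclo[4.1.0]heptan-2-ol
Conditions: VO(acac)2 (cat.), t-BuOOH, CH2Cl2, 0 °C → rt
Reagents that add atoms: tert-butyl hydroperoxide, CC(C)(C)OO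
Why: Vanadium-catalysed hydroxyl-directed epoxidation delivers oxygen to the alkene face syn to the pseudoaxial allylic hydroxyl, which is also the face anti to the tertiary silyl ether, so both epoxide centres should form cis to the C4′ oxygen.

Step 16
Reactants: 26 epoxy alcohol from step 15
Product: 27 5-{(1R,2S,5R,6S)-2-[(tert-butyldimethylsilyl)oxy]-5-[(triethylsilyl)oxy]-7-oxabicyclo[4.1.0]heptan-2-yl}-2,4-bis[2-(trimethylsilyl)ethoxy]pyridine
Conditions: TESCl, imidazole, DMF, rt
Reagents that add atoms: chlorotriethylsilane, CC[Si](Cl)(CC)CC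
Why: O-Silylation protects the secondary alcohol for the lithiation.

Step 17
Reactants: 27 bis-silylated epoxide from step 16; 15 (1R,2S,4aR,8aR)-2-methyl-1,2,4a,5,6,7,8,8a-octahydronaphthalene-1-carbaldehyde
Product: 29 secondary carbinol joining decalin C1 to pyridine C3 (both carbinol epimers), via 3-lithiopyridine 28 (not isolated)
Conditions: n-BuLi, THF, −78 → −30 °C; 15, −78 °C; then H2O
Reagents that add atoms: none
Why: Directed ortho-lithiation at C3, the only ring position flanked by both alkoxy groups, followed by addition of the aryllithium to the aldehyde, gives two carbinol epimers that converge in the next step.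

Step 18
Reactants: 29 carbinol from step 17
Product: 30 aryl ketone (fully protected 1-deoxyfischerin)
Conditions: DMP, NaHCO3, CH2Cl2, rt
Reagents that add atoms: none
Why: Periodinane (Dess–Martin) oxidation of the hindered benzylic-type carbinol gives the aryl ketone, and C1, now α to the ketone, keeps or relaxes to the favoured all-trans arrangement.

Step 19
Reactants: 30 protected ketone from step 18
Product: 31 1-deoxyfischerin (N–H pyridone)
Conditions: TBAF, AcOH, THF, 0 → 40 °C
Reagents that add atoms: none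
Why: Fluoride cleaves both silyl ethers and attacks silicon of the two 2-(trimethylsilyl)ethyl ethers, which fragment with loss of ethene (Peterson-type β-elimination) to unveil the 4-hydroxy-2-pyridone, while acetic acid buffering guards the epoxy diol against base-induced epoxide migration.

Step 20
Reactants: 31 1-deoxyfischerin
Product: 33 fischerin, via tetrakis(trimethylsilyl) derivative 32 (not isolated)
Conditions: (Me3Si)2NH, TMSCl (cat.), CH2Cl2, reflux; MoO5·pyridine·HMPA, CH2Cl2, rt; then aq. Na4EDTA, MeOH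
Reagents that add atoms: oxodiperoxomolybdenum(pyridine)(hexamethylphosphoric triamide), O=[Mo]12(OO1)OO2.c1ccncc1.CN(C)P(=O)(N(C)C)N(C)C
Why: N-Hydroxylation of a 2-pyridone through its O-silyl lactim: persilylation makes the ring nitrogen nucleophilic, the peroxo-molybdenum complex transfers oxygen to it and aqueous work-up gives the 1-hydroxy-2-pyridone, a transformation known for 3-acyl-4-hydroxy-2-pyridones.

**Compound list**

1 | (1Z,3Z)-cycloocta-1,3-diene | C1CC/C=C\C=C/C1 | starting material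
2 | (1Z,3E)-cycloocta-1,3-diene | C1CC/C=C\C=C\C1 | intermediate
3 | cis-bicyclo[4.2.0]oct-7-ene (meso) | C1=C[C@@H]2CCCC[C@H]12 | intermediate
4 | butyl vinyl ether | CCCCOC=C | starting material
5 | (1R,2R)-1-[(Z)-2-butoxyethenyl]-2-ethenylcyclohexane (cis) | C=C[C@H]1CCCC[C@H]1/C=C\OCCCC | intermediate
6 | 2-[(1S,2R)-2-ethenylcyclohexyl]acetaldehyde (cis) | C=C[C@H]1CCCC[C@H]1CC=O | intermediate
7 | 2-[(1S,2R)-2-ethenylcyclohexyl]acetic acid | C=C[C@H]1CCCC[C@H]1CC(=O)O | intermediate
8 | (2R,3E)-pent-3-en-2-ol | C/C=C/[C@@H](C)O | starting material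
9 | (2R,3E)-pent-3-en-2-yl 2-[(1S,2R)-2-ethenylcyclohexyl]acetate | C=C[C@H]1CCCC[C@H]1CC(=O)O[C@H](C)/C=C/C | intermediate
10 | (E)-O-trimethylsilyl ketene acetal of 9 (ring residue cis to the pentenyloxy group) | C=C[C@H]1CCCC[C@H]1/C=C(/O[Si](C)(C)C)\O[C@H](C)/C=C/C | intermediate
11 | trimethylsilyl (2R,3S,4E)-2-[(1R,2R)-2-ethenylcyclohexyl]-3-methylhex-4-enoate | C[Si](C)(C)OC(=O)[C@H]([C@@H](C)/C=C/C)[C@@H]1CCCC[C@@H]1C=C | intermediate
12 | (2R,3S,4E)-2-[(1R,2R)-2-ethenylcyclohexyl]-3-methylhex-4-enoic acid | OC(=O)[C@H]([C@@H](C)/C=C/C)[C@@H]1CCCC[C@@H]1C=C | intermediate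
13 | (1R,2S,4aR,8aR)-2-methyl-1,2,4a,5,6,7,8,8a-octahydronaphthalene-1-carboxylic acid (cis-fused) | C[C@H]1C=C[C@H]2CCCC[C@H]2[C@@H]1C(=O)O | intermediate
14 | [(1R,2S,4aR,8aR)-2-methyl-1,2,4a,5,6,7,8,8a-octahydronaphthalen-1-yl]methanol | C[C@H]1C=C[C@H]2CCCC[C@H]2[C@@H]1CO | intermediate
15 | (1R,2S,4aR,8aR)-2-methyl-1,2,4a,5,6,7,8,8a-octahydronaphthalene-1-carbaldehyde | C[C@H]1C=C[C@H]2CCCC[C@H]2[C@@H]1C=O | intermediate
16 | 5-bromo-2,4-dichloropyridine | Clc1cc(Cl)c(Br)cn1 | starting material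
17 | 5-bromo-2,4-bis[2-(trimethylsilyl)ethoxy]pyridine | C[Si](C)(C)CCOc1cc(OCC[Si](C)(C)C)c(Br)cn1 | intermediate
18 | (4S)-4-hydroxycyclohex-2-en-1-one | O=C1C=C[C@@H](O)CC1 | starting material
19 | (4S)-4-[(trimethylsilyl)oxy]cyclohex-2-en-1-one | O=C1C=C[C@@H](O[Si](C)(C)C)CC1 | intermediate
20 | {4,6-bis[2-(trimethylsilyl)ethoxy]pyridin-3-yl}lithium | [Li]c1cnc(OCC[Si](C)(C)C)cc1OCC[Si](C)(C)C | intermediate
21 | lithium (1R,4S)-1-{4,6-bis[2-(trimethylsilyl)ethoxy]pyridin-3-yl}-4-[(trimethylsilyl)oxy]cyclohex-2-en-1-olate | C[Si](C)(C)CCOc1cc(OCC[Si](C)(C)C)c(cn1)[C@@]1(O[Li])CC[C@H](O[Si](C)(C)C)C=C1 | intermediate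
22 | 5-{(1R,4S)-1-[(tert-butyldimethylsilyl)oxy]-4-[(trimethylsilyl)oxy]cyclohex-2-en-1-yl}-2,4-bis[2-(trimethylsilyl)ethoxy]pyridine (both silyloxy groups on one face, pyridyl on the other) | C[Si](C)(C)CCOc1cc(OCC[Si](C)(C)C)c(cn1)[C@@]1(O[Si](C)(C)C(C)(C)C)CC[C@H](O[Si](C)(C)C)C=C1 | intermediate
23 | (1S,4R)-4-{4,6-bis[2-(trimethylsilyl)ethoxy]pyridin-3-yl}-4-[(tert-butyldimethylsilyl)oxy]cyclohex-2-en-1-ol (OH cis to OTBS) | C[Si](C)(C)CCOc1cc(OCC[Si](C)(C)C)c(cn1)[C@@]1(O[Si](C)(C)C(C)(C)C)CC[C@H](O)C=C1 | intermediate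
24 | (1R,4R)-4-{4,6-bis[2-(trimethylsilyl)ethoxy]pyridin-3-yl}-4-[(tert-butyldimethylsilyl)oxy]cyclohex-2-en-1-yl 4-nitrobenzoate (ester oxygen trans to OTBS) | C[Si](C)(C)CCOc1cc(OCC[Si](C)(C)C)c(cn1)[C@@]1(O[Si](C)(C)C(C)(C)C)CC[C@@H](OC(=O)c2ccc(cc2)[N+](=O)[O-])C=C1 | intermediate
25 | (1R,4R)-4-{4,6-bis[2-(trimethylsilyl)ethoxy]pyridin-3-yl}-4-[(tert-butyldimethylsilyl)oxy]cyclohex-2-en-1-ol (OH trans to OTBS, cis to pyridyl) | C[Si](C)(C)CCOc1cc(OCC[Si](C)(C)C)c(cn1)[C@@]1(O[Si](C)(C)C(C)(C)C)CC[C@@H](O)C=C1 | intermediate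
26 | (1R,2R,5S,6R)-5-{4,6-bis[2-(trimethylsilyl)ethoxy]pyridin-3-yl}-5-[(tert-butyldimethylsilyl)oxy]-7-oxabicyclo[4.1.0]heptan-2-ol (epoxide cis to OH and pyridyl, trans to OTBS) | C[Si](C)(C)CCOc1cc(OCC[Si](C)(C)C)c(cn1)[C@@]1(O[Si](C)(C)C(C)(C)C)CC[C@@H](O)[C@H]2O[C@H]21 | intermediate
27 | 5-{(1R,2S,5R,6S)-2-[(tert-butyldimethylsilyl)oxy]-5-[(triethylsilyl)oxy]-7-oxabicyclo[4.1.0]heptan-2-yl}-2,4-bis[2-(trimethylsilyl)ethoxy]pyridine | C[Si](C)(C)CCOc1cc(OCC[Si](C)(C)C)c(cn1)[C@@]1(O[Si](C)(C)C(C)(C)C)CC[C@@H](O[Si](CC)(CC)CC)[C@H]2O[C@H]21 | intermediate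
28 | 3-lithio derivative of 27 | [Li]c1c(OCC[Si](C)(C)C)ncc(c1OCC[Si](C)(C)C)[C@@]1(O[Si](C)(C)C(C)(C)C)CC[C@@H](O[Si](CC)(CC)CC)[C@H]2O[C@H]21 | intermediate
29 | [(1R,2S,4aR,8aR)-2-methyl-octahydronaphthalen-1-yl](pyridin-3-yl)methanol, pyridine substituted as in 27 (mixture of carbinol epimers) | C[C@H]1C=C[C@H]2CCCC[C@H]2[C@@H]1C(O)c1c(OCC[Si](C)(C)C)ncc(c1OCC[Si](C)(C)C)[C@@]1(O[Si](C)(C)C(C)(C)C)CC[C@@H](O[Si](CC)(CC)CC)[C@H]2O[C@H]21 | intermediate
30 | aryl ketone from 29 (2,4-bis-TMSE, 1′-O-TBS, 4′-O-TES protected 1-deoxyfischerin) | C[C@H]1C=C[C@H]2CCCC[C@H]2[C@@H]1C(=O)c1c(OCC[Si](C)(C)C)ncc(c1OCC[Si](C)(C)C)[C@@]1(O[Si](C)(C)C(C)(C)C)CC[C@@H](O[Si](CC)(CC)CC)[C@H]2O[C@H]21 | intermediate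
31 | 1-deoxyfischerin: 5-[(1R,2S,5R,6R)-2,5-dihydroxy-7-oxabicyclo[4.1.0]heptan-2-yl]-4-hydroxy-3-[(1R,2S,4aR,8aR)-2-methyl-1,2,4a,5,6,7,8,8a-octahydronaphthalene-1-carbonyl]pyridin-2(1H)-one | C[C@H]1C=C[C@H]2CCCC[C@H]2[C@@H]1C(=O)c1c(O)c([C@@]2(O)CC[C@@H](O)[C@H]3O[C@H]32)c[nH]c1=O | intermediate
32 | tetrakis(trimethylsilyl) derivative of 31 (2-O, 4-O and both alcohol oxygens silylated) | C[C@H]1C=C[C@H]2CCCC[C@H]2[C@@H]1C(=O)c1c(O[Si](C)(C)C)ncc(c1O[Si](C)(C)C)[C@@]1(O[Si](C)(C)C)CC[C@@H](O[Si](C)(C)C)[C@H]2O[C@H]21 | intermediate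
33 | fischerin: 5-[(1R,2S,5R,6R)-2,5-dihydroxy-7-oxabicyclo[4.1.0]heptan-2-yl]-1,4-dihydroxy-3-[(1R,2S,4aR,8aR)-2-methyl-1,2,4a,5,6,7,8,8a-octahydronaphthalene-1-carbonyl]pyridin-2(1H)-one | C[C@H]1C=C[C@H]2CCCC[C@H]2[C@@H]1C(=O)c1c(O)c([C@@]2(O)CC[C@@H](O)[C@H]3O[C@H]32)cn(O)c1=O | target

**Totals and risks**

Total step count: 20. Longest linear sequence: 12 steps (1 → 33 through steps 1–8 and 17–20).

Steps most likely to fail:

Step 20. The peroxo-molybdenum reagent may react sluggishly with the hindered acyl-substituted silyloxypyridine, or it may also epoxidise the decalin alkene. The fallback puts the N–O bond in before the decalin is attached; it sets out from 27 and comes back at 33. Oxidation of 27 with mCPBA (no alkene is present at this stage) should give the pyridine N-oxide F6. Electrophilic iodination with NIS at the only activated ring position then gives the 3-iodide F7. Iodine–magnesium exchange with i-PrMgCl·LiCl at −40 °C gives the arylmagnesium chloride F8, which is added to aldehyde 15 and quenched with aqueous NH4Cl to give the carbinol F9. Periodinane oxidation gives the ketone F10. Buffered TBAF then removes all silicon-based groups; loss of the 2-O-alkyl group from the N-oxide unmasks the 1-hydroxy-2-pyridone directly, giving 33.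

Step 2. Discrimination between the two enantiotopic ring carbons may be insufficient, or the product vinyl group may undergo secondary cross-metathesis. The fallback replaces catalyst control by classical resolution; it sets out from 3 and comes back at 7. Ring-opening cross-metathesis of 3 with 4 using the achiral catalyst (H2IMes)(PCy3)Cl2Ru=CHPh should give 5 together with the enantiomeric enol ether F1. Acid hydrolysis gives 6 together with the enantiomeric aldehyde F2, and Pinnick oxidation gives 7 together with the enantiomeric acid F3. Crystallisation of the racemic acid with (R)-1-phenylethylamine (or its enantiomer, whichever gives the less soluble salt of 7) gives the diastereomerically pure ammonium salt F4, and acidification with HCl returns 7.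

Step 13. The activated allylic oxyphosphonium ion may eliminate to the cyclohexadiene, ionise, or be attacked in the SN2′ sense. The fallback inverts C4′ by a redox pair instead of by substitution; it sets out from 23 and comes back at 25. Periodinane oxidation of 23 gives the enone F5, and reagent-controlled oxazaborolidine (CBS) reduction with (S)-Me-CBS and catecholborane should deliver hydride to the face that gives 25.

Further compounds
F1 | step 2 | (1S,2S)-1-[(Z)-2-butoxyethenyl]-2-ethenylcyclohexane (enantiomer of 5) | C=C[C@@H]1CCCC[C@@H]1/C=C\OCCCC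
F2 | step 2 | 2-[(1R,2S)-2-ethenylcyclohexyl]acetaldehyde (enantiomer of 6) | C=C[C@@H]1CCCC[C@@H]1CC=O
F3 | step 2 | 2-[(1R,2S)-2-ethenylcyclohexyl]acetic acid (enantiomer of 7) | C=C[C@@H]1CCCC[C@@H]1CC(=O)O
F4 | step 2 | (1R)-1-phenylethan-1-aminium 2-[(1S,2R)-2-ethenylcyclohexyl]acetate | C=C[C@H]1CCCC[C@H]1CC(=O)[O-].C[C@@H]([NH3+])c1ccccc1
F5 | step 13 | (4R)-4-{4,6-bis[2-(trimethylsilyl)ethoxy]pyridin-3-yl}-4-[(tert-butyldimethylsilyl)oxy]cyclohex-2-en-1-one | C[Si](C)(C)CCOc1cc(OCC[Si](C)(C)C)c(cn1)[C@@]1(O[Si](C)(C)C(C)(C)C)CCC(=O)C=C1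
F6 | step 20 | 1-oxide of 27 | C[Si](C)(C)CCOc1cc(OCC[Si](C)(C)C)c(c[n+]1[O-])[C@@]1(O[Si](C)(C)C(C)(C)C)CC[C@@H](O[Si](CC)(CC)CC)[C@H]2O[C@H]21
F7 | step 20 | 3-iodo derivative of the 1-oxide of 27 | C[Si](C)(C)CCOc1c(I)c(OCC[Si](C)(C)C)c(c[n+]1[O-])[C@@]1(O[Si](C)(C)C(C)(C)C)CC[C@@H](O[Si](CC)(CC)CC)[C@H]2O[C@H]21
F8 | step 20 | 3-(chloromagnesio) derivative of the 1-oxide of 27 | Cl[Mg]c1c(OCC[Si](C)(C)C)[n+]([O-])cc(c1OCC[Si](C)(C)C)[C@@]1(O[Si](C)(C)C(C)(C)C)CC[C@@H](O[Si](CC)(CC)CC)[C@H]2O[C@H]21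
F9 | step 20 | pyridine 1-oxide of carbinol 29 (mixture of carbinol epimers) | C[C@H]1C=C[C@H]2CCCC[C@H]2[C@@H]1C(O)c1c(OCC[Si](C)(C)C)[n+]([O-])cc(c1OCC[Si](C)(C)C)[C@@]1(O[Si](C)(C)C(C)(C)C)CC[C@@H](O[Si](CC)(CC)CC)[C@H]2O[C@H]21
F10 | step 20 | pyridine 1-oxide of ketone 30 | C[C@H]1C=C[C@H]2CCCC[C@H]2[C@@H]1C(=O)c1c(OCC[Si](C)(C)C)[n+]([O-])cc(c1OCC[Si](C)(C)C)[C@@]1(O[Si](C)(C)C(C)(C)C)CC[C@@H](O[Si](CC)(CC)CC)[C@H]2O[C@H]21
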